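**Plan**
- Retrosynthetic cuts, with the side chain numbered C1' (benzylic) to C15': first the O–Si and O–acetyl groups, then C9'–C10' (alkene CH to the acetoxy-bearing carbon), then C8'=C9', then C1'–C2' next to the benzene ring.
- Enabling feature: C10' is an sp3 carbon that carries oxygen and is bonded directly to sp2 C9' of the Z C8'=C9' alkene. A C10'–O bond is the stereoretentive oxidation product of a C10'–B bond. C9' and C10' can therefore first be gathered on one boron atom and then joined by a 1,2-shift.
- C10' is C1 of hexan-1-ol used with reversed polarity. Its diisopropylcarbamate directs the lithiation and later leaves, so the carbon acts as a chiral carbenoid. Boron is the temporary tether and ends as the C10' oxygen.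
- Forward order: orsellinic acid → silyl-protected ester → benzylic alkylation with 8-bromooct-1-ene → Z-selective cross-metathesis with vinyl-B(pin) → lithiation–borylation–oxidation → acetylation → one fluoride deprotection. The benzene ring is bought and no ring is built.
- Stereochemistry: 10R comes from (−)-sparteine in the deprotonation and is relayed by stereospecific steps. 8Z comes from the metathesis catalyst and is retained in the migration.

Key step: step 6

Assumption: the SMILES is read as the 8Z,10R isomer, and orsellinic acid, (−)-sparteine and the molybdenum alkylidene of step 4 are taken as purchasable.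

**Step 1**
Reactants: 1 orsellinic acid (2,4-dihydroxy-6-methylbenzoic acid)
Product: 2 2-(trimethylsilyl)ethyl 2,4-dihydroxy-6-methylbenzoate
Conditions: Me3SiCH2CH2OH (1.05 equiv), PPh3, DIAD, THF, 0 °C to rt
Reagents that add atoms: 2-(trimethylsilyl)ethanol, C[Si](C)(C)CCO
Why: Mitsunobu esterification, in which the carboxylic acid, by far the most acidic site of 1, is O-alkylated by the activated primary alcohol at or below room temperature, so that acyl activation of a hindered acid that loses CO2 easily is avoided and both phenols stay free.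

**Step 2**
Reactants: 2 2-(trimethylsilyl)ethyl 2,4-dihydroxy-6-methylbenzoate
Product: 3 2-(trimethylsilyl)ethyl 2-methyl-4,6-bis(triisopropylsilyloxy)benzoate
Conditions: TIPSOTf (2.4 equiv), 2,6-lutidine, CH2Cl2, 0 °C to rt
Reagents that add atoms: triisopropylsilyl triflate, CC(C)[Si](C(C)C)(C(C)C)OS(=O)(=O)C(F)(F)F
Why: Silyl ether formation with the reactive triflate overcomes the hydrogen bond of the ortho phenol to the ester and should give two aryl TIPS ethers that tolerate base and fall to fluoride.

**Step 3**
Reactants: 3 2-(trimethylsilyl)ethyl 2-methyl-4,6-bis(triisopropylsilyloxy)benzoate; 4 8-bromooct-1-ene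
Product: 6 2-(trimethylsilyl)ethyl 2-(non-8-en-1-yl)-4,6-bis(triisopropylsilyloxy)benzoate, via lithiated toluate 5 (not isolated)
Conditions: LDA (1.15 equiv), THF, −78 °C; then 4 (1.5 equiv), DMPU, −78 to −20 °C
Reagents that add atoms: none
Why: Lateral lithiation and alkylation of an ortho-toluate, in which the ester stabilises the benzylic anion 5 as an extended enolate that displaces the primary bromide by SN2, while the two ortho substituents and the bulky ester slow self-condensation.

**Step 4**
Reactants: 6 2-(trimethylsilyl)ethyl 2-(non-8-en-1-yl)-4,6-bis(triisopropylsilyloxy)benzoate; 7 vinylboronic acid pinacol ester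
Product: 8 2-(trimethylsilyl)ethyl 2-[(8Z)-9-(4,4,5,5-tetramethyl-1,3,2-dioxaborolan-2-yl)non-8-en-1-yl]-4,6-bis(triisopropylsilyloxy)benzoate
Conditions: 7 (3 equiv), Mo(N-2,6-i-Pr2C6H3)(CHCMe2Ph)(NC4H4)(O-2,6-(2,4,6-i-Pr3C6H2)2C6H3) (5 mol %), benzene, 22 °C, 100 torr
Reagents that add atoms: none
Why: Catalyst-controlled Z-selective olefin cross-metathesis of a terminal alkene with vinyl-B(pin), in which the very large aryloxide of the monoaryloxide pyrrolide molybdenum alkylidene forces both metallacyclobutane substituents toward the small imido ligand, so that the cis-alkenylboronate should form kinetically while removal of ethylene drives the exchange.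

**Step 5**
Reactants: 9 hexan-1-ol
Product: 10 hexyl N,N-diisopropylcarbamate
Conditions: i-Pr2NCOCl, Et3N, CH2Cl2, reflux
Reagents that add atoms: N,N-diisopropylcarbamoyl chloride, CC(C)N(C(C)C)C(=O)Cl
Why: Carbamoylation of a primary alcohol with a carbamoyl chloride installs the group that directs the lithiation and later serves as the leaving group.

**Step 6**
Reactants: 10 hexyl N,N-diisopropylcarbamate; 8 2-(trimethylsilyl)ethyl 2-[(8Z)-9-(4,4,5,5-tetramethyl-1,3,2-dioxaborolan-2-yl)non-8-en-1-yl]-4,6-bis(triisopropylsilyloxy)benzoate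
Product: 14 2-(trimethylsilyl)ethyl 2-[(8Z,10R)-10-hydroxypentadec-8-en-1-yl]-4,6-bis(triisopropylsilyloxy)benzoate, via lithiated carbamate 11 (not isolated), via boronate complex 12 (not isolated), via allylic boronic ester 13 (not isolated)
Conditions: 10 (1.1 equiv), (−)-sparteine (1.1 equiv), s-BuLi (1.05 equiv), Et2O, −78 °C, 5 h; cannulated into 8 (1.0 equiv) in Et2O, −78 °C, 1 h; MgBr2·OEt2 (2 equiv), −78 °C to reflux, 12 h; then NaBO3·4H2O, THF/H2O, rt
Reagents that add atoms: sodium perborate tetrahydrate (oxygen donor), [Na+].[Na+].O[B-]1(O)OO[B-](O)(O)OO1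
Why: s-BuLi/(−)-sparteine removes the pro-S hydrogen at C1 of 10, with the carbamate C=O holding lithium, to give the configurationally stable (S)-carbanion 11, which is the future carbinol carbon with reversed polarity. Carbanion 11 attacks the empty orbital on boron of 8 with retention to give boronate 12, in which both carbons to be joined sit on one boron atom, and with MgBr2 pulling on the carbamate the (Z)-alkenyl group shifts from boron to carbon antiperiplanar to the leaving OC(O)N(i-Pr)2 group with inversion (1,2-metallate rearrangement), which forms the C9'–C10' bond and gives (R)-13. The closest known reaction type is the lithiation–borylation (reagent-controlled Matteson-type homologation) of pinacol cis-alkenylboronates with sparteine-ligated lithiated primary O-alkyl carbamates, and no ring is closed. The C10' stereocentre is controlled only by the chiral diamine in the deprotonation and is then carried through two stereospecific events and the stereoretentive boron-to-oxygen oxidation, so that (−)-sparteine should lead to 10R. The migrating sp2 carbon keeps its geometry, so the Z-alkene of 8 is carried over unchanged, and pinacol allylboronates resist 1,3-borotropic shift at these temperatures, so oxidation should give the untransposed allylic alcohol. The step needs attack at boron rather than at the ester or the benzylic CH2, which is secured because the ester is flanked by two ortho substituents, boronate formation is very fast at −78 °C, and 11 is added to 8 so that boron is always in excess.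

**Step 7**
Reactants: 14 2-(trimethylsilyl)ethyl 2-[(8Z,10R)-10-hydroxypentadec-8-en-1-yl]-4,6-bis(triisopropylsilyloxy)benzoate
Product: 15 2-(trimethylsilyl)ethyl 2-[(8Z,10R)-10-acetoxypentadec-8-en-1-yl]-4,6-bis(triisopropylsilyloxy)benzoate
Conditions: Ac2O, pyridine, DMAP (cat.), CH2Cl2, 0 °C to rt
Reagents that add atoms: acetic anhydride, CC(=O)OC(C)=O
Why: DMAP-catalysed acylation of the only free hydroxyl group takes place at oxygen and touches neither the C10' stereocentre nor the alkene.

**Step 8**
Reactants: 15 2-(trimethylsilyl)ethyl 2-[(8Z,10R)-10-acetoxypentadec-8-en-1-yl]-4,6-bis(triisopropylsilyloxy)benzoate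
Product: 16 2-[(8Z,10R)-10-acetoxypentadec-8-en-1-yl]-4,6-dihydroxybenzoic acid (target)
Conditions: TBAF (3.5 equiv), THF, 0 °C to rt; cold 0.5 M HCl to pH 3
Reagents that add atoms: none
Why: Fluoride-induced desilylation cleaves both aryl O–Si bonds and fragments the 2-(trimethylsilyl)ethyl ester to ethylene, Me3SiF and the carboxylate by attack at silicon remote from the hindered carbonyl, which should leave the secondary acetate and the Z-alkene alone, and the cold, mildly acidic work-up avoids decarboxylation.

**Compound list**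
1 | orsellinic acid (2,4-dihydroxy-6-methylbenzoic acid) | Cc1cc(O)cc(O)c1C(=O)O | starting material
2 | 2-(trimethylsilyl)ethyl 2,4-dihydroxy-6-methylbenzoate | Cc1cc(O)cc(O)c1C(=O)OCC[Si](C)(C)C | intermediate
3 | 2-(trimethylsilyl)ethyl 2-methyl-4,6-bis(triisopropylsilyloxy)benzoate | Cc1cc(O[Si](C(C)C)(C(C)C)C(C)C)cc(O[Si](C(C)C)(C(C)C)C(C)C)c1C(=O)OCC[Si](C)(C)C | intermediate
4 | 8-bromooct-1-ene | C=CCCCCCCBr | starting material
5 | benzylic lithium derivative (extended enolate) of 3 | [Li]Cc1cc(O[Si](C(C)C)(C(C)C)C(C)C)cc(O[Si](C(C)C)(C(C)C)C(C)C)c1C(=O)OCC[Si](C)(C)C | intermediate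
6 | 2-(trimethylsilyl)ethyl 2-(non-8-en-1-yl)-4,6-bis(triisopropylsilyloxy)benzoate | C=CCCCCCCCc1cc(O[Si](C(C)C)(C(C)C)C(C)C)cc(O[Si](C(C)C)(C(C)C)C(C)C)c1C(=O)OCC[Si](C)(C)C | intermediate
7 | vinylboronic acid pinacol ester | C=CB1OC(C)(C)C(C)(C)O1 | starting material
8 | 2-(trimethylsilyl)ethyl 2-[(8Z)-9-(4,4,5,5-tetramethyl-1,3,2-dioxaborolan-2-yl)non-8-en-1-yl]-4,6-bis(triisopropylsilyloxy)benzoate | CC1(C)OB(/C=C\CCCCCCCc2cc(O[Si](C(C)C)(C(C)C)C(C)C)cc(O[Si](C(C)C)(C(C)C)C(C)C)c2C(=O)OCC[Si](C)(C)C)OC1(C)C | intermediate
9 | hexan-1-ol | CCCCCCO | starting material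
10 | hexyl N,N-diisopropylcarbamate | CCCCCCOC(=O)N(C(C)C)C(C)C | intermediate
11 | (S)-1-lithiohexyl N,N-diisopropylcarbamate, (−)-sparteine complex (ligand not drawn) | CCCCC[C@H]([Li])OC(=O)N(C(C)C)C(C)C | intermediate
12 | lithium boronate from 11 and 8, (S) at the carbamoyloxy carbon, Z-alkenyl group on boron | CCCCC[C@H]([B-]1(/C=C\CCCCCCCc2cc(O[Si](C(C)C)(C(C)C)C(C)C)cc(O[Si](C(C)C)(C(C)C)C(C)C)c2C(=O)OCC[Si](C)(C)C)OC(C)(C)C(C)(C)O1)OC(=O)N(C(C)C)C(C)C.[Li+] | intermediate
13 | 2-(trimethylsilyl)ethyl 2-[(8Z,10R)-10-(4,4,5,5-tetramethyl-1,3,2-dioxaborolan-2-yl)pentadec-8-en-1-yl]-4,6-bis(triisopropylsilyloxy)benzoate | CCCCC[C@@H](B1OC(C)(C)C(C)(C)O1)/C=C\CCCCCCCc1cc(O[Si](C(C)C)(C(C)C)C(C)C)cc(O[Si](C(C)C)(C(C)C)C(C)C)c1C(=O)OCC[Si](C)(C)C | intermediate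
14 | 2-(trimethylsilyl)ethyl 2-[(8Z,10R)-10-hydroxypentadec-8-en-1-yl]-4,6-bis(triisopropylsilyloxy)benzoate | CCCCC[C@@H](O)/C=C\CCCCCCCc1cc(O[Si](C(C)C)(C(C)C)C(C)C)cc(O[Si](C(C)C)(C(C)C)C(C)C)c1C(=O)OCC[Si](C)(C)C | intermediate
15 | 2-(trimethylsilyl)ethyl 2-[(8Z,10R)-10-acetoxypentadec-8-en-1-yl]-4,6-bis(triisopropylsilyloxy)benzoate | CCCCC[C@H](/C=C\CCCCCCCc1cc(O[Si](C(C)C)(C(C)C)C(C)C)cc(O[Si](C(C)C)(C(C)C)C(C)C)c1C(=O)OCC[Si](C)(C)C)OC(C)=O | intermediate
16 | 2-[(8Z,10R)-10-acetoxypentadec-8-en-1-yl]-4,6-dihydroxybenzoic acid | CCCCC[C@H](/C=C\CCCCCCCc1cc(O)cc(O)c1C(=O)O)OC(C)=O | target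

**Step count and risk**
- Total step count: 8.
- Longest linear sequence: 7 (steps 1, 2, 3, 4, 6, 7, 8).

**Steps most likely to fail**

1. **Step 6.**
   - What may go wrong: the benzylic CH2 may be deprotonated, or the ester attacked, before the carbanion is captured at boron. The 1,2-migration may be incomplete. The aryl silyl ethers may be partly lost during the oxidation.
   - Fallback: it sets out from 8 and comes back at 14.
   - Iododeboronation of 8 with I2 and aqueous NaOH in THF at 0 °C, which proceeds with retention of geometry, should give the (Z)-alkenyl iodide F1.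
   - F1 is then coupled with commercial hexanal in a catalytic asymmetric Nozaki–Hiyama–Kishi reaction. The conditions are CrCl2, a chiral oxazoline–sulfonamide ligand, NiCl2(2,9-dimethyl-1,10-phenanthroline), Mn, Cp2ZrCl2, MeCN, rt.
   - This joins the same two carbons by reductive union of two electrophiles. It tolerates esters and silyl ethers and keeps the geometry of a disubstituted cis-alkenyl iodide. C10' is set by the ligand enantiomer chosen.

2. **Step 4.**
   - What may go wrong: Z/E control may be poor, 6 may homodimerise, or the alkylidene may be deactivated by protic traces.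
   - Fallback: it sets out from 6 and comes back at 8.
   - Lemieux–Johnson cleavage (OsO4 cat., NaIO4, 2,6-lutidine, dioxane/H2O) should give the aldehyde F2.
   - Lithiated trimethylsilyldiazomethane in THF from −78 °C to rt (Colvin rearrangement) homologates F2 to the terminal alkyne F3.
   - Rhodium-catalysed trans-hydroboration of F3 ([Rh(cod)Cl]2, P(i-Pr)3, Et3N, pinacolborane, cyclohexane, rt), which runs through a vinylidene complex, should deliver the cis-alkenylboronate 8.

3. **Step 3.**
   - What may go wrong: the benzylic anion may self-condense with unreacted ester, substitution at the unactivated bromide may be slow, or HBr may be eliminated from 4.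
   - Fallback: it sets out from 3 and 4 and comes back at 6, with the polarity of the two partners exchanged.
   - Anion 5 is quenched at −78 °C by inverse addition to BrCl2CCCl2Br, which should give the benzylic bromide F4.
   - Bromide 4 is converted with Mg in THF into oct-7-enylmagnesium bromide F5.
   - A copper-catalysed Grignard cross-coupling of F4 with F5 (Li2CuCl4 cat., THF, −78 to 0 °C) should form the same C1'–C2' bond.

**Further compounds**
F1 | step 6 | 2-(trimethylsilyl)ethyl 2-[(8Z)-9-iodonon-8-en-1-yl]-4,6-bis(triisopropylsilyloxy)benzoate | I/C=C\CCCCCCCc1cc(O[Si](C(C)C)(C(C)C)C(C)C)cc(O[Si](C(C)C)(C(C)C)C(C)C)c1C(=O)OCC[Si](C)(C)C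
F2 | step 4 | 2-(trimethylsilyl)ethyl 2-(8-oxooctyl)-4,6-bis(triisopropylsilyloxy)benzoate | O=CCCCCCCCc1cc(O[Si](C(C)C)(C(C)C)C(C)C)cc(O[Si](C(C)C)(C(C)C)C(C)C)c1C(=O)OCC[Si](C)(C)C
F3 | step 4 | 2-(trimethylsilyl)ethyl 2-(non-8-yn-1-yl)-4,6-bis(triisopropylsilyloxy)benzoate | C#CCCCCCCCc1cc(O[Si](C(C)C)(C(C)C)C(C)C)cc(O[Si](C(C)C)(C(C)C)C(C)C)c1C(=O)OCC[Si](C)(C)C
F4 | step 3 | 2-(trimethylsilyl)ethyl 2-(bromomethyl)-4,6-bis(triisopropylsilyloxy)benzoate | BrCc1cc(O[Si](C(C)C)(C(C)C)C(C)C)cc(O[Si](C(C)C)(C(C)C)C(C)C)c1C(=O)OCC[Si](C)(C)C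
F5 | step 3 | oct-7-enylmagnesium bromide | C=CCCCCCC[Mg]Br
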